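The runs were computed with constants of no real substance; noise was put on by code.

1. I wanted Pdt2, the ring, and the steps thought possible bring it by way of Imd. Sbt and Spx make Imd, and Imd then either closes to Pdt2 or meets a second Sbt and becomes Spx3. The gas Spx2 keeps feeding Spx.

in all of them: Spx2 48 mM (held)

| run | Sbt | temperature | remark | time |
|---|---|---|---|---|
| Saturday's | 0.70 M | 15 °C | run made earlier |  |
| Monday's | 1.1 M | 50 °C | run made earlier |  |
| winter | 0.50 M | 50 °C |  | 100 min |
| dusk | 0.50 M | 20 °C |  | 100 min |
| dawn | 0.50 M | 80 °C |  | 100 min |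
| summer | 0.50 M |  | at 20 °C until 50 min, from then on at 80 °C | 100 min |

| Saturday's: time / min | Saturday's: Pdt2 / % | Monday's: time / min | Monday's: Pdt2 / % |
|---|---|---|---|
| 50.0 | 3.5 | 5.00 | 4.8 |
| 80.0 | 7.3 | 8.00 | 8.6 |
| 150 | 15.9 | 12.0 | 13.6 |
| 180 | 19.2 | 15.0 | 16.6 |
| 240 | 23.6 | 25.0 | 26.8 |
| 300 | 29.0 | 40.0 | 38.2 |
| 360 | 31.7 | 60.0 | 48.8 |

(each reading ± 0.5 percentage points)

- a species is counted by the Sbt in it: one Spx3 counts as two
- at the start none of Spx is dissolved
- the numbers in the tables scatter by 0.5 percentage points (one standard deviation)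
- steps thought possible: Sbt + Spx -> Imd; Imd -> Pdt2; Sbt + Imd -> Spx3; Spx2 <-> Spx; 2 Spx -> Pdt

- the flask that comes out highest in amount of Pdt2, in percent of the Sbt charged, or "all alike" when all lie within 1.5 percentage points (winter / dusk / dawn / summer / all alike)
- Pdt2 at the end, in percent of the Sbt charged, winter
- Pdt2 at the end, in percent of the Sbt charged, dusk
- Pdt2 at the end, in percent of the Sbt charged, dawn
- Pdt2 at the end, in percent of the Sbt charged, summer

2. I wrote the balance of Sbt. Let K, the selectivity factor, be the trapping rate over the closing rate per unit of cSbt, so that K·cSbt Imd are trapped for each Imd that closes. A closed Imd costs one Sbt and a trapped one costs two, so while Imd holds about steady each Sbt spent gives 1/(1 + 2·K·cSbt) of Pdt2. The speed of spending cancels from this count, and Spx with it.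

3. The forecast, extrapolating from the runs, put its K at 1.5 per M at 20 °C and 0.17 per M at 80 °C, and I took these in the sense above. For dusk, 2·K·cSbt at the charge came to 1.50. I call this the trapping number x. For dawn it came to 0.170, a smaller number.

4. Summing the balance as Sbt falls to a share a gives Pdt2 plus Imd = ln[(1 + x)/(1 + x·a)]/x. With a = 0, this gave me an estimated end share of 61.1 % for dusk and 92.4 % for dawn, well above it.

5. The forecast's K at 50 °C, the temperature of winter, was 0.45 per M, which gave winter an x of 0.450. Summer spends its first half at 20 °C, with the x of dusk. Dawn's x was the smallest of the three, so I chose dawn.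

6. The forecast also chose dawn: 71 % for winter, 19 % for dusk, 91 % for dawn and 80 % for summer. Its dawn figure lies just under my estimate, which rests on its K. Its ground: “Hot conditions favour ring closure, so dawn is best.”

7. The flasks gave 72.6 % for winter, 18.3 % for dusk, 87.7 % for dawn and 78.7 % for summer, so dawn came out highest, as forecast. Dusk still held 47.7 % of its Sbt and 7.88 % as Imd at 100 min. Putting that Sbt into the sum with x = 1.50 and taking off the Imd gives 17.2 % of Pdt2.

    Sbt + Spx → Imd (k = 0.120 /M/min, Ea = 48.0 kJ/mol)
    Imd → Pdt2 (k = 0.0250 /min, Ea = 81.0 kJ/mol)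
    Sbt + Imd → Spx3 (k = 0.0520 /M/min, Ea = 53.0 kJ/mol)
    Spx2 ⇌ Spx, rate k4*(csat - [Spx]) (kL = 1.60 /min)
    2 Spx → Pdt (k = 0.250 /M/min, Ea = 46.0 kJ/mol)
    (constants at 20 °C)

8. Dusk left until 3.0 h had 26.5 % of its Sbt and 5.52 % as Imd. The same x gives 33.3 % of Pdt2 there, and the computed flask gives 31.7 %.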